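**Strategy.** Ring A (C1 CHO, C2 Me, C3 chain, C4 Me, C5 H, C6 OH) is split into two three-carbon halves. C2–C3–C4 is a masked 3-alkylpentane-2,4-dione; C5–C6–C1 plus the formyl carbon is a masked acetoacetate. Because the dione half is symmetric about C3, one TiCl4-mediated [3+3] cyclocondensation forges C4–C5 and C1–C2, closes ring A and places all five substituents unambiguously. The precursor is the trimethylsilyl enol ether of acetylacetone whose C3 carries a CH2CH2 link to the (S)-citramalic acid stereocentre, locked as an acetonide dioxolanone. Afterwards the reactive lactone becomes a vinyl carbinol while the hindered ester waits as latent CHO. Ring B enters by Heck arylation.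

Key step: step 8

Remark: the four bonds of the citramalate stereocentre are never broken, and the priority order O > one-carbon unit (CO2H, lactone C=O, lactol CH, CHO, CH=) > CH2 > CH3 holds in every compound, so the descriptor stays S from 1 to 23.

Step 1
Reactants: 1 (S)-citramalic acid
Product: 2 2-[(4S)-2,2,4-trimethyl-5-oxo-1,3-dioxolan-4-yl]acetic acid
Conditions: Me2C(OMe)2, p-TsOH·H2O (cat.), CH2Cl2, rt
Reagents that add atoms: 2,2-dimethoxypropane COC(C)(C)OC
Why: Acid-catalysed transketalisation closes the five-membered dioxolanone across the tertiary OH and the adjacent carboxyl in preference to the six-membered alternative, which leaves the CH2CO2H arm free and breaks no bond at the stereocentre.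

Step 2
Reactants: 2 2-[(4S)-2,2,4-trimethyl-5-oxo-1,3-dioxolan-4-yl]acetic acid
Product: 3 (5S)-5-(2-hydroxyethyl)-2,2,5-trimethyl-1,3-dioxolan-4-one
Conditions: BH3·THF (1.3 equiv), THF, 0 °C → rt; MeOH quench, evaporation, used crude
Reagents that add atoms: none
Why: Chemoselective borane reduction takes a free carboxylic acid through its acyloxyborane much faster than a lactone, and the neutral quench with direct use of crude 3 should forestall migration of the lactone onto the new primary alcohol.

Step 3
Reactants: 3 (5S)-5-(2-hydroxyethyl)-2,2,5-trimethyl-1,3-dioxolan-4-one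
Product: 4 (5S)-5-(2-iodoethyl)-2,2,5-trimethyl-1,3-dioxolan-4-one
Conditions: I2, PPh3, imidazole, CH2Cl2, 0 °C
Reagents that add atoms: iodine II
Why: Appel-type iodination activates the primary alcohol as its alkoxyphosphonium salt and displaces it with iodide under nearly neutral conditions that ketal and lactone tolerate.

Step 4
Reactants: 4 (5S)-5-(2-iodoethyl)-2,2,5-trimethyl-1,3-dioxolan-4-one, 5 acetylacetone (3 equiv)
Product: 6 3-{2-[(4S)-2,2,4-trimethyl-5-oxo-1,3-dioxolan-4-yl]ethyl}pentane-2,4-dione
Conditions: K2CO3, acetone, reflux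
Reagents that add atoms: none
Why: SN2 C-alkylation of the soft potassium enolate of acetylacetone by a primary iodide is the standard entry to 3-alkylpentane-2,4-diones; excess 5 curbs dialkylation, and the stereocentre carries no acidic hydrogen.

Step 5
Reactants: 6 3-{2-[(4S)-2,2,4-trimethyl-5-oxo-1,3-dioxolan-4-yl]ethyl}pentane-2,4-dione
Product: 7 3-{2-[(4S)-2,2,4-trimethyl-5-oxo-1,3-dioxolan-4-yl]ethyl}-4-(trimethylsilyloxy)pent-3-en-2-one (E/Z mixture)
Conditions: Me3SiCl, Et3N, toluene, rt; filtration under argon, used crude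
Reagents that add atoms: chlorotrimethylsilane C[Si](C)(C)Cl
Why: Amine-promoted O-silylation of the 1,3-diketone gives the vinylogous silyl ester, and the alkene geometry is irrelevant because both oxygenated carbons end up as equivalent ring positions.

Step 6
Reactants: 8 methyl acetoacetate
Product: 9 methyl 3-(trimethylsilyloxy)but-2-enoate
Conditions: Me3SiCl, Et3N, pentane, rt
Reagents that add atoms: chlorotrimethylsilane C[Si](C)(C)Cl
Why: The same amine-promoted O-silylation traps the enol of the β-keto ester.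

Step 7
Reactants: 9 methyl 3-(trimethylsilyloxy)but-2-enoate
Product: 11 1-methoxy-1,3-bis(trimethylsilyloxy)buta-1,3-diene, via lithium dienolate 10 (not isolated)
Conditions: LiN(i-Pr)2 (commercial solution), THF, −78 °C; Me3SiCl, −78 → 20 °C
Reagents that add atoms: chlorotrimethylsilane C[Si](C)(C)Cl
Why: Kinetic γ-deprotonation gives dienolate 10, which is silylated on the ester oxygen (silyl ketene acetal formation) to the doubly masked acetoacetate dianion.

Step 8
Reactants: 7 3-{2-[(4S)-2,2,4-trimethyl-5-oxo-1,3-dioxolan-4-yl]ethyl}-4-(trimethylsilyloxy)pent-3-en-2-one, 11 1-methoxy-1,3-bis(trimethylsilyloxy)buta-1,3-diene (1.5 equiv)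
Product: 14 methyl 6-hydroxy-2,4-dimethyl-3-{2-[(4S)-2,2,4-trimethyl-5-oxo-1,3-dioxolan-4-yl]ethyl}benzoate, via open-chain enedione keto ester 12 (not isolated), via cyclohexenone aldol 13 (not isolated)
Conditions: TiCl4 (1.1 equiv), 4 Å molecular sieves, CH2Cl2 (concentrated), −78 → 20 °C; sat. aq NaHCO3
Reagents that add atoms: none
Why: TiCl4 binds the most Lewis-basic oxygen present, the vinylogous-ester carbonyl of 7, and the terminal CH2 of 11 (its most nucleophilic carbon) adds to the silyloxy-bearing carbon and expels silanolate to give 12. The central β-keto ester carbon of 12, as its titanium enolate, then attacks the remaining acetyl carbonyl in a 6-(enolendo)-exo-trig aldol closure to 13, and loss of water followed by enolisation aromatises ring A. This is the established formal [3+3] cyclocondensation of 1,3-bis(silyloxy)-1,3-dienes with 3-silyloxy-2-en-1-ones, a reaction type already applied to 3-alkyl-4-silyloxypent-3-en-2-ones. No lasting stereocentre is created (those of 13 vanish on aromatisation), and the citramalate centre is quaternary and flanked by a carbonyl, so it can neither enolise nor readily ionise at its C–O bond. The only selectivity required is terminal-carbon-first attack of the diene, because the two oxygenated carbons of the pentanedione half are equivalent and either orientation leads to 14. The sensitive site is the ketal carbon of the dioxolanone, so TiCl4 is held near one equivalent, sieves bind the water released and the quench is basic.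

Step 9
Reactants: 14 methyl 6-hydroxy-2,4-dimethyl-3-{2-[(4S)-2,2,4-trimethyl-5-oxo-1,3-dioxolan-4-yl]ethyl}benzoate
Product: 15 methyl 6-hydroxy-3-{2-[(4S)-5-hydroxy-2,2,4-trimethyl-1,3-dioxolan-4-yl]ethyl}-2,4-dimethylbenzoate (lactol, both C5 epimers)
Conditions: i-Bu2AlH (2.3 equiv), CH2Cl2, −78 °C; aq potassium sodium tartrate, used crude
Reagents that add atoms: none
Why: Partial lactone-to-lactol reduction stops at the tetrahedral aluminium alkoxide at −78 °C, while the first equivalent converts the phenol into an aluminium phenoxide whose electron donation, together with the two ortho substituents, keeps the aromatic ester inert.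

Step 10
Reactants: 15 methyl 6-hydroxy-3-{2-[(4S)-5-hydroxy-2,2,4-trimethyl-1,3-dioxolan-4-yl]ethyl}-2,4-dimethylbenzoate
Product: 17 methyl 6-hydroxy-3-[(3S)-3-hydroxy-3-methylpent-4-en-1-yl]-2,4-dimethylbenzoate, via hydroxy aldehyde 16 (not isolated)
Conditions: Ph3PCH3Br (6 equiv), KOt-Bu (5.5 equiv), THF, 0 °C → rt
Reagents that add atoms: methyltriphenylphosphonium bromide C[P+](c1ccccc1)(c1ccccc1)c1ccccc1.[Br-]
Why: In this Wittig methylenation of a lactol, base opens 15 to 16 with loss of acetone, and the ylide, in excess to cover the acidic OH groups and the acetone, converts the only aldehyde present into the terminal alkene next to a stereocentre that cannot epimerise.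

Step 11
Reactants: 17 methyl 6-hydroxy-3-[(3S)-3-hydroxy-3-methylpent-4-en-1-yl]-2,4-dimethylbenzoate
Product: 18 2-(hydroxymethyl)-4-[(3S)-3-hydroxy-3-methylpent-4-en-1-yl]-3,5-dimethylphenol
Conditions: LiAlH4 (3 equiv), THF, 0 °C → rt; aq potassium sodium tartrate (no acid)
Reagents that add atoms: none
Why: Hydride reduction of the hindered salicylate as its phenoxide should stop at the salicyl alcohol at or below room temperature, and the isolated terminal alkene and the tertiary alkoxide are inert to LiAlH4.

Step 12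
Reactants: 18 2-(hydroxymethyl)-4-[(3S)-3-hydroxy-3-methylpent-4-en-1-yl]-3,5-dimethylphenol
Product: 19 6-hydroxy-3-[(3S)-3-hydroxy-3-methylpent-4-en-1-yl]-2,4-dimethylbenzaldehyde
Conditions: activated MnO2 (excess), CH2Cl2, rt
Reagents that add atoms: none
Why: Heterogeneous MnO2 oxidation is selective for the benzylic alcohol, since the tertiary allylic alcohol has no carbinol hydrogen, and the hydrogen-bonded salicylaldehyde resists further oxidation.

Step 13
Reactants: 20 bromohydroquinone (2-bromobenzene-1,4-diol)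
Product: 21 2-bromo-1,4-bis(tert-butyldimethylsilyloxy)benzene
Conditions: t-BuMe2SiCl (2.4 equiv), imidazole, DMF, rt
Reagents that add atoms: tert-butyldimethylsilyl chloride CC(C)(C)[Si](C)(C)Cl
Why: Imidazole-promoted silylation masks both phenols of ring B so that neither chromene formation nor hydroquinone oxidation can interfere with the coupling.

Step 14
Reactants: 19 6-hydroxy-3-[(3S)-3-hydroxy-3-methylpent-4-en-1-yl]-2,4-dimethylbenzaldehyde, 21 2-bromo-1,4-bis(tert-butyldimethylsilyloxy)benzene
Product: 22 3-{(3S,4E)-5-[2,5-bis(tert-butyldimethylsilyloxy)phenyl]-3-hydroxy-3-methylpent-4-en-1-yl}-6-hydroxy-2,4-dimethylbenzaldehyde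
Conditions: Pd2(dba)3 (2.5 mol %), [HP(t-Bu)3]BF4 (10 mol %), Cy2NMe, dioxane, 80 °C
Reagents that add atoms: none
Why: In this Heck arylation the aryl group adds to the unhindered CH2 terminus, and because the carbinol carbon bears no hydrogen, syn β-hydride elimination can only give the conjugated E-styryl carbinol, as is well established for 2-methylbut-3-en-2-ol type alkenes.

Step 15
Reactants: 22 3-{(3S,4E)-5-[2,5-bis(tert-butyldimethylsilyloxy)phenyl]-3-hydroxy-3-methylpent-4-en-1-yl}-6-hydroxy-2,4-dimethylbenzaldehyde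
Product: 23 3-[(3S,4E)-5-(2,5-dihydroxyphenyl)-3-hydroxy-3-methylpent-4-en-1-yl]-6-hydroxy-2,4-dimethylbenzaldehyde (target)
Conditions: Bu4NF (2.5 equiv), AcOH (2.5 equiv), THF, 0 °C, argon
Reagents that add atoms: none
Why: Fluoride cleaves the two aryl silyl ethers, and the acetic acid buffer with exclusion of air avoids both autoxidation of the hydroquinone phenoxide and acid ionisation of the tertiary allylic alcohol.

**Compound list**

1 | (S)-citramalic acid, (2S)-2-hydroxy-2-methylbutanedioic acid | OC(=O)C[C@](C)(O)C(=O)O | starting material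
2 | 2-[(4S)-2,2,4-trimethyl-5-oxo-1,3-dioxolan-4-yl]acetic acid | OC(=O)C[C@]1(C)OC(C)(C)OC1=O | intermediate
3 | (5S)-5-(2-hydroxyethyl)-2,2,5-trimethyl-1,3-dioxolan-4-one | OCC[C@]1(C)OC(C)(C)OC1=O | intermediate
4 | (5S)-5-(2-iodoethyl)-2,2,5-trimethyl-1,3-dioxolan-4-one | ICC[C@]1(C)OC(C)(C)OC1=O | intermediate
5 | acetylacetone | CC(=O)CC(C)=O | starting material
6 | 3-{2-[(4S)-2,2,4-trimethyl-5-oxo-1,3-dioxolan-4-yl]ethyl}pentane-2,4-dione | CC(=O)C(CC[C@]1(C)OC(C)(C)OC1=O)C(C)=O | intermediate
7 | 3-{2-[(4S)-2,2,4-trimethyl-5-oxo-1,3-dioxolan-4-yl]ethyl}-4-(trimethylsilyloxy)pent-3-en-2-one (E/Z mixture) | CC(=O)C(CC[C@]1(C)OC(C)(C)OC1=O)=C(C)O[Si](C)(C)C | intermediate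
8 | methyl acetoacetate | COC(=O)CC(C)=O | starting material
9 | methyl 3-(trimethylsilyloxy)but-2-enoate | COC(=O)C=C(C)O[Si](C)(C)C | intermediate
10 | lithium dienolate of 9 (not isolated) | [Li+].COC([O-])=CC(=C)O[Si](C)(C)C | intermediate
11 | 1-methoxy-1,3-bis(trimethylsilyloxy)buta-1,3-diene | COC(O[Si](C)(C)C)=CC(=C)O[Si](C)(C)C | intermediate
12 | methyl 5-methyl-3,7-dioxo-6-{2-[(4S)-2,2,4-trimethyl-5-oxo-1,3-dioxolan-4-yl]ethyl}oct-5-enoate (drawn metal-free, titanium-bound in the flask, not isolated) | COC(=O)CC(=O)CC(C)=C(CC[C@]1(C)OC(C)(C)OC1=O)C(C)=O | intermediate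
13 | methyl 2-hydroxy-2,4-dimethyl-6-oxo-3-{2-[(4S)-2,2,4-trimethyl-5-oxo-1,3-dioxolan-4-yl]ethyl}cyclohex-3-ene-1-carboxylate (drawn metal-free, not isolated) | COC(=O)C1C(=O)CC(C)=C(CC[C@]2(C)OC(C)(C)OC2=O)C1(C)O | intermediate
14 | methyl 6-hydroxy-2,4-dimethyl-3-{2-[(4S)-2,2,4-trimethyl-5-oxo-1,3-dioxolan-4-yl]ethyl}benzoate | COC(=O)c1c(O)cc(C)c(CC[C@]2(C)OC(C)(C)OC2=O)c1C | intermediate
15 | methyl 6-hydroxy-3-{2-[(4S)-5-hydroxy-2,2,4-trimethyl-1,3-dioxolan-4-yl]ethyl}-2,4-dimethylbenzoate (lactol epimers) | COC(=O)c1c(O)cc(C)c(CC[C@]2(C)OC(C)(C)OC2O)c1C | intermediate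
16 | methyl 6-hydroxy-3-[(3S)-3-hydroxy-3-methyl-4-oxobutyl]-2,4-dimethylbenzoate (not isolated) | COC(=O)c1c(O)cc(C)c(CC[C@](C)(O)C=O)c1C | intermediate
17 | methyl 6-hydroxy-3-[(3S)-3-hydroxy-3-methylpent-4-en-1-yl]-2,4-dimethylbenzoate | COC(=O)c1c(O)cc(C)c(CC[C@](C)(O)C=C)c1C | intermediate
18 | 2-(hydroxymethyl)-4-[(3S)-3-hydroxy-3-methylpent-4-en-1-yl]-3,5-dimethylphenol | OCc1c(O)cc(C)c(CC[C@](C)(O)C=C)c1C | intermediate
19 | 6-hydroxy-3-[(3S)-3-hydroxy-3-methylpent-4-en-1-yl]-2,4-dimethylbenzaldehyde | O=Cc1c(O)cc(C)c(CC[C@](C)(O)C=C)c1C | intermediate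
20 | bromohydroquinone | Oc1ccc(O)c(Br)c1 | starting material
21 | 2-bromo-1,4-bis(tert-butyldimethylsilyloxy)benzene | Brc1cc(O[Si](C)(C)C(C)(C)C)ccc1O[Si](C)(C)C(C)(C)C | intermediate
22 | 3-{(3S,4E)-5-[2,5-bis(tert-butyldimethylsilyloxy)phenyl]-3-hydroxy-3-methylpent-4-en-1-yl}-6-hydroxy-2,4-dimethylbenzaldehyde | Cc1cc(O)c(C=O)c(C)c1CC[C@](C)(O)/C=C/c1cc(O[Si](C)(C)C(C)(C)C)ccc1O[Si](C)(C)C(C)(C)C | intermediate
23 | 3-[(3S,4E)-5-(2,5-dihydroxyphenyl)-3-hydroxy-3-methylpent-4-en-1-yl]-6-hydroxy-2,4-dimethylbenzaldehyde | Cc1cc(O)c(C=O)c(C)c1CC[C@](C)(O)/C=C/c1cc(O)ccc1O | target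

**Totals.** The route has 15 steps in all. The longest linear sequence is 12 steps (steps 1–5, 8–12, 14, 15).

**Steps most likely to fail**

Step 8.
- What may go wrong: TiCl4 may also engage the lactone carbonyl and ionise the ketal carbon of the dioxolanone. The diene could then add there, or acetone could be stripped off. The congested tetrasubstituted silyloxy enone may also react too slowly to outrun this.
- Fallback (sets out from 4, 5 and 11, returns at 14): ring A is closed first without the chain, and the chain is attached afterwards by cross-coupling. Acetylacetone 5 is O-silylated (Me3SiCl, Et3N) to 4-(trimethylsilyloxy)pent-3-en-2-one F1. This undergoes the parent TiCl4 cyclocondensation with 11 to give methyl 6-hydroxy-2,4-dimethylbenzoate F2. Bromination para to the phenol (NBS, MeCN, 0 °C) should give methyl 3-bromo-6-hydroxy-2,4-dimethylbenzoate F3. Iodide 4 is converted with zinc dust and LiCl in THF into {2-[(4S)-2,2,4-trimethyl-5-oxo-1,3-dioxolan-4-yl]ethyl}zinc iodide F4. A Negishi coupling of F3 with F4 then delivers 14 (Pd(OAc)2, SPhos, THF, slow addition of the zinc reagent so that the hydrogen-bonded phenol is tolerated).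

Step 10.
- What may go wrong: the alkoxide of the liberated α-hydroxy aldehyde may undergo α-ketol rearrangement or oligomerise before it is methylenated, and the released acetone drains the ylide.
- Fallback (sets out from 15, returns at 17): a two-stage Peterson olefination replaces the ylide with a fast carbonyl addition. Me3SiCH2MgCl (excess, THF, −78 → 0 °C) opens the lactol and adds to the aldehyde to give methyl 3-[(3S)-3,4-dihydroxy-3-methyl-5-(trimethylsilyl)pentyl]-6-hydroxy-2,4-dimethylbenzoate F5. KH in THF then triggers syn elimination of silanolate to give 17.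

Step 14.
- What may go wrong: oxidative addition of zerovalent palladium into the electron-rich, ortho-silyloxy bromide may be slow. Catalyst decay, silyl loss or phenoxide-directed arylation of the formyl C–H bond could then compete.
- Fallback (sets out from 19, returns at 22): the alkene is made by cross-metathesis instead of C–H arylation. 2,5-Dihydroxybenzaldehyde F6 is bis-silylated (t-BuMe2SiCl, imidazole, DMF) to 2,5-bis(tert-butyldimethylsilyloxy)benzaldehyde F7. Methylenation (Ph3PCH3Br, KOt-Bu, THF) gives 2,5-bis(tert-butyldimethylsilyloxy)styrene F8. Cross-metathesis of 19 with F8 (second-generation Hoveyda-Grubbs catalyst, CH2Cl2, 40 °C) should give the E-alkene 22.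

**Further compounds**

F1 | step 8 | 4-(trimethylsilyloxy)pent-3-en-2-one | CC(=O)C=C(C)O[Si](C)(C)C
F2 | step 8 | methyl 6-hydroxy-2,4-dimethylbenzoate | COC(=O)c1c(O)cc(C)cc1C
F3 | step 8 | methyl 3-bromo-6-hydroxy-2,4-dimethylbenzoate | COC(=O)c1c(O)cc(C)c(Br)c1C
F4 | step 8 | {2-[(4S)-2,2,4-trimethyl-5-oxo-1,3-dioxolan-4-yl]ethyl}zinc iodide | I[Zn]CC[C@]1(C)OC(C)(C)OC1=O
F5 | step 10 | methyl 3-[(3S)-3,4-dihydroxy-3-methyl-5-(trimethylsilyl)pentyl]-6-hydroxy-2,4-dimethylbenzoate | COC(=O)c1c(O)cc(C)c(CC[C@](C)(O)C(O)C[Si](C)(C)C)c1C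
F6 | step 14 | 2,5-dihydroxybenzaldehyde (purchased) | O=Cc1cc(O)ccc1O
F7 | step 14 | 2,5-bis(tert-butyldimethylsilyloxy)benzaldehyde | O=Cc1cc(O[Si](C)(C)C(C)(C)C)ccc1O[Si](C)(C)C(C)(C)C
F8 | step 14 | 2,5-bis(tert-butyldimethylsilyloxy)styrene | C=Cc1cc(O[Si](C)(C)C(C)(C)C)ccc1O[Si](C)(C)C(C)(C)C
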